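Time is the trouble here: by 3.0 h the G has long been falling while X stands still, so the share asked is a race between what stays of G and how much X was made early.

| flask | J | L | remark | time |
|---|---|---|---|---|
| beta | 0.045 M | 0.60 equiv | run made earlier |  |
| eta | 0.045 M | 1.2 equiv | run made earlier |  |
| green | 0.045 M | 0.600 equiv (fed, over 40 min) | all else is in the flask from the start; the feed brings no volume worth counting | 3.0 h |
| red | 0.045 M (fed, over 40 min) | 0.600 equiv | all else is in the flask from the start; the feed brings no volume worth counting | 3.0 h |
| amber | 0.045 M | 0.600 equiv (fed, over 4.0 min) | all else is in the flask from the start; the feed brings no volume worth counting | 3.0 h |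
| blue | 0.045 M | 0.600 equiv | everything together at the start | 3.0 h |

| run | time / min | G / % | X / % |
|---|---|---|---|
| beta | 8.00 | 16.9 | 7.8 |
| beta | 15.0 | 20.8 | 9.2 |
| beta | 25.0 | 21.9 | 9.8 |
| beta | 40.0 | 21.8 | 9.7 |
| beta | 60.0 | 17.6 | 10.4 |
| beta | 120 | 7.4 | 9.9 |
| eta | 10.0 | 27.6 | 24.2 |
| eta | 20.0 | 31.7 | 27.0 |
| eta | 25.0 | 32.8 | 25.6 |
| eta | 40.0 | 32.5 | 28.5 |
| eta | 50.0 | 29.7 | 28.4 |

(each reading ± 0.5 percentage points)

- the flask with the highest share of G in G plus X ("all alike" if they lie within 1.5 percentage points) (green / red / amber / blue / all alike)
- share of G in G plus X at the end, green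
- share of G in G plus X at the end, red
- share of G in G plus X at the end, amber
- share of G in G plus X at the end, blue

- G is meant together with its D
- steps thought possible: G -> E; J + 2 L -> X; J + L -> G; L + G <-> D

Read beta first. G plus X levels at 31.7%, about half of the L charged, as if each G held a second L as D. So you treat L as the limiting reagent, and you look at what the recipe does to the split and to the hour at which G starts to fall. Since X takes two L and G one, the split should follow free L, so freeze that. Take mean free L up to the first reading as half the charge, and beta gives 1.54 per equiv. Call this s, the selectivity factor: X formed per G formed per equiv of free L. Eta, from another charge, reads 1.46.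

Now my chain for green. Beta's first reading gives G at 0.0704 min⁻¹ of J per equiv of free L. With two L taken per G, uptake matches the feed at a steady free L of 0.107 equiv. Then X/G is 0.164, and if green's total reaches beta's, which is my assumption, that splits it into G 27.2% and X 4.46%. Beta's tail falls at 0.0144 min⁻¹; running that from the end of the feed leaves G 3.61%.

The weak link is that clock's start. Beta's tail, run back from its 60.0 min reading, meets the 25.0 min reading only 19.9 min after it, a lag read off scattered readings, so I start green's clock that much later: G 4.81%, share 51.8%. I commit to green first.

The forecast says green, with green 47%, red 29%, amber 26%, blue 23%, on the ground that “X is second order in L”. My green stands higher.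

The flask gives green 51.9%, red 28.0%, amber 25.4%, blue 21.1%, so green leads.

    G → E (k = 0.0210 min⁻¹)
    J + 2 L → X (k = 59.0 M⁻² min⁻¹)
    J + L → G (k = 2.00 M⁻¹ min⁻¹)
    L + G ⇌ D, settled at all times (K = 170 M⁻¹)

In green at 0.586 h, L goes into G 3.1 times as fast as into X, which is X per G of 0.161 against the frozen 0.164; at 3.00 h that L ratio is 77, with 0.81% of the L charge free. On the neighbour like green with 1.00 equiv of L, scaling free L and the plateau with the charge gives X/G 0.273 and X 11.3%; that flask holds 12.3% at 3.00 h.

The readings come from a simulation with constants of no real substance, and the scatter is random.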